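**Plan**

1. Numbering follows the drimane terpenoids: ring A = C1–C5 and C10, ring B = C5–C10, CH3 groups on C4 (two), C8 and C10, chain C11–C17 on C9. The retrosynthesis cuts C14–C15 (diene), then C9–C11 (ring to chain), then C1–C2 and C3–C4 of ring A together, which removes the CH2–CH2 unit C2–C3 as acrolein.
2. Enabling feature: in ring A the gem-dimethyl carbon C4 sits on the ring-fusion CH (C5) and the CH2 C1 sits on the quaternary C10. C4 is therefore the Markovnikov tertiary radical of an isopropenyl group and C1 an aldehyde, held 1,4 across the C5–C10 bond; ring B with exactly this isopropenyl group, the C8 methyl and the C9 oxygen is (R)-carvone.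
3. Forward, rings: ring B is present from the start. C10 receives CH3, then CH2OH (oxidised to the C1 aldehyde). One iron-hydride operation joins acrolein by radical conjugate addition (C3–C4) and aldol (C1–C2) and closes ring A. The helpers (1-OH, 2-CHO, C1=C2) are then removed and the C9 ketone becomes the C8=C9 enol triflate.
4. Forward, chain: Negishi coupling at C9 with a C11–C14 butynyl unit, then carboalumination (C13 methyl) and cross-coupling with a separately made C15–C17 iodoalkene ester.
5. Stereochemistry: C5 comes from (R)-carvone. C10 is set by hydroxymethylation of the enolate anti to the isopropenyl group, which fixes the trans fusion before ring A exists. C17 comes from methyl (S)-3-hydroxy-2-methylpropanoate; 13E from syn carboalumination; 15E from Takai olefination.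

Key step: step 4

**Route**

Step 1
Reactants: 1 (R)-(−)-carvone; 2 iodomethane
Product: 4 (5R,6S)-2,6-dimethyl-5-(prop-1-en-2-yl)cyclohex-2-en-1-one (trans-6-methylcarvone), via lithium dienolate of carvone 3 (not isolated)
Conditions: LiN(i-Pr)2 (1.1 equiv), THF, −78 °C; MeI, −78 → 0 °C
Reagents that add atoms: iodomethane, CI
Why: Enolate alkylation: LiN(i-Pr)2 removes the kinetically favoured α′-proton of the cross-conjugated enone (the future C10) and dienolate 3 should be methylated mainly anti to the isopropenyl group; the configuration of this centre is of no consequence because it is enolised again in step 2.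

Step 2
Reactants: 4 trans-6-methylcarvone; 5 formaldehyde
Product: 7 (5S,6R)-6-(hydroxymethyl)-2,6-dimethyl-5-(prop-1-en-2-yl)cyclohex-2-en-1-one, via lithium dienolate of methylcarvone 6 (not isolated)
Conditions: LiN(i-Pr)2 (1.2 equiv), THF, −78 °C; CH2O (gas from cracked paraformaldehyde, excess), −78 °C; AcOH, −78 °C
Reagents that add atoms: formaldehyde, C=O
Why: Aldol addition (hydroxymethylation) of the fully substituted lithium dienolate 6: formaldehyde should approach anti to the isopropenyl group on C5, which sets the quaternary C10 with CH2OH trans and CH3 cis to that group (the relation that becomes the trans ring fusion), and the cold acidic quench prevents retro-aldol cleavage.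

Step 3
Reactants: 7 hydroxymethyl ketone
Product: 8 (1R,6S)-1,3-dimethyl-2-oxo-6-(prop-1-en-2-yl)cyclohex-3-ene-1-carbaldehyde
Conditions: Dess–Martin periodinane (1.3 equiv), pyridine, CH2Cl2, 0 °C → rt
Reagents that add atoms: none
Why: Dess–Martin oxidation turns the neopentyl primary alcohol into the non-enolisable C1 aldehyde under neutral, non-aqueous conditions that should avoid retro-aldol and retro-Claisen cleavage of the β-dicarbonyl array; no stereocentre is touched.

Step 4
Reactants: 8 keto aldehyde; 9 acrolein
Product: 11 2α-formyl-1β-hydroxy-11-nordrim-7-en-9-one (trans-fused; expected main C1/C2 diastereomer), via open-chain aldehyde enolate 10 (not isolated)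
Conditions: Fe(acac)3 (30 mol %), PhSiH3 (2.5 equiv), acrolein (3 equiv), EtOH/(CH2OH)2 5:1, 0 °C → rt
Reagents that add atoms: acrolein, C=CC=O
Why: Fe(acac)3 and PhSiH3 give an iron hydride that transfers a hydrogen atom to the terminal CH2 of the isopropenyl group (Markovnikov), so that the tertiary radical at C4 adds to the β-carbon of acrolein (C3–C4 bond, quaternary gem-dimethyl C4), divalent iron reduces the resulting α-formyl radical to enolate 10, and 10 attacks the C1 aldehyde held on C10 (C1–C2 bond). The closest known reaction type is the hydrogen-atom-transfer-initiated radical conjugate addition–aldol annulation (radical–polar crossover) of γ,δ-unsaturated aldehydes with enones and enals, an extension of iron-hydride reductive olefin coupling. Ring A is closed in the aldol event by a 6-(enolexo)-exo-trig attack through a chair in which the C5–C4 and C10–C1 bonds are both pseudo-equatorial on ring B, so the fusion can only be trans. The new centres C1 (OH) and C2 (CHO) are set by this chair (both substituents expected equatorial) but are temporary, since both carbons become sp2 in step 5 and CH2 in steps 6 and 7; C5 and C10 are untouched. The step needs chemoselective hydrogen-atom transfer to the isopropenyl alkene in the presence of the C7=C8 enone, and aldol at C1 and not at the C9 ketone. The first is secured by the electron-rich, 1,1-disubstituted nature of that alkene and by excess acrolein as the fastest radical trap, the second by the higher electrophilicity of the aldehyde and by the fact that attack at C9 would give a bridged ring.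

Step 5
Reactants: 11 β-hydroxy aldehyde
Product: 12 9-oxo-11-nordrima-1,7-diene-2-carbaldehyde
Conditions: p-TsOH·H2O (0.1 equiv), PhMe, 60 °C
Reagents that add atoms: none
Why: Acid-catalysed dehydration of the β-hydroxy aldehyde (completion of an aldol condensation) can only give the conjugated C1=C2 enal because C10 is quaternary, and all C1/C2 diastereomers of 11 converge on 12.

Step 6
Reactants: 12 enal
Product: 13 11-nordrima-1,7-dien-9-one [(4aS,8aS)-2,5,5,8a-tetramethyl-4a,5,6,8a-tetrahydronaphthalen-1(4H)-one]
Conditions: RhCl(PPh3)3 (1.1 equiv), PhMe, 110 °C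
Reagents that add atoms: none
Why: Tsuji–Wilkinson decarbonylation: monovalent rhodium inserts into the formyl C–H bond, CO migrates to the metal and reductive elimination returns a vinyl C–H bond, so the formyl helper leaves as bound CO while the enone is untouched; a shift of the ring-A double bond would be harmless because it is hydrogenated next.

Step 7
Reactants: 13 dienone
Product: 14 11-nordrim-7-en-9-one [(4aS,8aS)-2,5,5,8a-tetramethyl-4a,5,6,7,8,8a-hexahydronaphthalen-1(4H)-one]
Conditions: H2 (1–3 atm), RhCl(PPh3)3 (0.1 equiv), PhH/EtOH 1:1, rt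
Reagents that add atoms: none
Why: Homogeneous hydrogenation with RhCl(PPh3)3 should reduce the cis-disubstituted ring-A alkene and leave the trisubstituted conjugated C7=C8 bond, the selectivity known from the reduction of carvone to carvotanacetone; no stereocentre is formed.

Step 8
Reactants: 14 enone; 15 N-phenylbis(trifluoromethanesulfonimide)
Product: 17 (4aS,8aS)-2,5,5,8a-tetramethyl-3,4,4a,5,6,7,8,8a-octahydronaphthalen-1-yl trifluoromethanesulfonate, via lithium enolate 16 (not isolated)
Conditions: LiBH(sec-Bu)3 (1.1 equiv), THF, −78 °C; PhNTf2 (1.3 equiv), −78 °C → rt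
Reagents that add atoms: N-phenylbis(trifluoromethanesulfonimide), O=S(=O)(N(c1ccccc1)S(=O)(=O)C(F)(F)F)C(F)(F)F
Why: Tandem conjugate reduction–enolate trapping: hydride adds to the β-unsubstituted C7 (1,2-attack is blocked by the quaternary C10) to give enolate 16 with the double bond only at C8=C9, and O-sulfonylation fixes the tetrasubstituted alkene of the target without ever creating a stereocentre at C8.

Step 9
Reactants: 17 enol triflate; 18 (4-bromobut-1-yn-1-yl)trimethylsilane
Product: 20 trimethyl{4-[(4aS,8aS)-2,5,5,8a-tetramethyl-3,4,4a,5,6,7,8,8a-octahydronaphthalen-1-yl]but-1-yn-1-yl}silane, via alkylzinc bromide 19 (not isolated)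
Conditions: 18, Zn dust, LiCl, THF, 50 °C; then 17, PdCl2(dppf) (5 mol %), THF/NMP, 60 °C
Reagents that add atoms: (4-bromobut-1-yn-1-yl)trimethylsilane, C[Si](C)(C)C#CCCBr
Why: Negishi coupling: zerovalent palladium formed from PdCl2(dppf) adds to the C9–OTf bond, the primary alkylzinc 19 transmetalates and the wide-bite-angle ligand favours reductive elimination over β-hydride elimination, which forms C9–C11 with the double bond held in place by the triflate.

Step 10
Reactants: 20 silyl alkyne
Product: 21 (4aS,8aS)-5-(but-3-yn-1-yl)-1,1,4a,6-tetramethyl-1,2,3,4,4a,7,8,8a-octahydronaphthalene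
Conditions: K2CO3 (0.2 equiv), MeOH/THF, rt
Reagents that add atoms: none
Why: Base-catalysed methanolysis of the C(sp)–Si bond (protodesilylation) frees the terminal alkyne needed for carbometalation, and nothing else in 20 reacts with K2CO3 in methanol.

Step 11
Reactants: 22 methyl (S)-3-hydroxy-2-methylpropanoate; 23 tert-butylchlorodimethylsilane
Product: 24 methyl (S)-3-[(tert-butyldimethylsilyl)oxy]-2-methylpropanoate
Conditions: TBSCl (1.1 equiv), imidazole (2 equiv), CH2Cl2, 0 °C → rt
Reagents that add atoms: tert-butylchlorodimethylsilane, CC(C)(C)[Si](C)(C)Cl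
Why: Standard silyl ether formation protects the primary alcohol so that the ester carbon can become the vinyl carbon C16; the α-stereocentre is not involved.

Step 12
Reactants: 24 silyl ether ester
Product: 25 (S)-3-[(tert-butyldimethylsilyl)oxy]-2-methylpropanal
Conditions: i-Bu2AlH (1.05 equiv), CH2Cl2, −78 °C; MeOH, aq. potassium sodium tartrate
Reagents that add atoms: none
Why: Partial ester reduction with i-Bu2AlH at −78 °C stops at the tetrahedral aluminium hemiacetal, which releases the aldehyde only on work-up; the configurationally labile α-methyl aldehyde is used at once without chromatography.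

Step 13
Reactants: 25 aldehyde; 26 iodoform
Product: 27 (R,E)-tert-butyl[(4-iodo-2-methylbut-3-en-1-yl)oxy]dimethylsilane
Conditions: CrCl2 (6 equiv), CHI3 (2 equiv), THF, 0 °C → rt
Reagents that add atoms: iodoform, IC(I)I
Why: Takai olefination: the geminal dichromium species from CHI3 and CrCl2 adds to the aldehyde and eliminates to the E-iodoalkene under non-basic conditions, so the α-stereocentre should be retained.

Step 14
Reactants: 27 silyl ether
Product: 28 (R,E)-4-iodo-2-methylbut-3-en-1-ol
Conditions: camphorsulfonic acid (0.1 equiv), MeOH/CH2Cl2, 0 °C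
Reagents that add atoms: none
Why: Acid-catalysed methanolysis (desilylation) cleaves the primary silyl ether without touching the iodoalkene or the allylic stereocentre.

Step 15
Reactants: 28 iodo alcohol; 29 water
Product: 30 (R,E)-4-iodo-2-methylbut-3-enoic acid
Conditions: TEMPO (0.2 equiv), PhI(OAc)2 (2.2 equiv), MeCN/H2O 1:1, rt
Reagents that add atoms: water, O
Why: Oxoammonium (TEMPO) oxidation takes the primary alcohol through the aldehyde hydrate to the acid at slightly acidic pH, conditions chosen so that the α-stereocentre is not enolised and the double bond does not move into conjugation.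

Step 16
Reactants: 30 iodo acid; 31 (trimethylsilyl)diazomethane
Product: 32 methyl (R,E)-4-iodo-2-methylbut-3-enoate
Conditions: Me3SiCHN2 (1.2 equiv), PhMe/MeOH 4:1, 0 °C
Reagents that add atoms: (trimethylsilyl)diazomethane, C[Si](C)(C)C=[N+]=[N-]
Why: Esterification with a diazomethane equivalent is base-free and fast, so the doubly activated α-hydrogen (allylic and α to the ester) should not be exchanged.

Step 17
Reactants: 21 terminal alkyne; 33 trimethylaluminium; 32 iodoalkene ester
Product: 36 methyl (2R,3E,5E)-2,6-dimethyl-8-[(4aS,8aS)-2,5,5,8a-tetramethyl-3,4,4a,5,6,7,8,8a-octahydronaphthalen-1-yl]octa-3,5-dienoate (the target), via alkenylalane 34 (not isolated), via alkenylzinc chloride 35 (not isolated)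
Conditions: AlMe3 (2.5 equiv), Cp2ZrCl2 (0.3 equiv), CH2Cl2, 0 °C → rt; evaporation; THF, ZnCl2 (1.2 equiv), 32, Pd(PPh3)4 (5 mol %), rt
Reagents that add atoms: trimethylaluminium, C[Al](C)C
Why: Zirconium-catalysed carboalumination adds CH3 and Al syn across the alkyne with CH3 on C13, which defines the 13E alkene in 34; transmetalation to zinc (35) and Negishi coupling with 32 proceed with retention at both alkenyl carbons (15E from step 13) under neutral conditions that should leave the C17 stereocentre and the ester–diene array untouched.

**Compound list**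

1 | (R)-(−)-carvone, (5R)-2-methyl-5-(prop-1-en-2-yl)cyclohex-2-en-1-one | O=C1C(C)=CC[C@@H](C(C)=C)C1 | starting material
2 | iodomethane | CI | starting material
3 | lithium α′-dienolate of 1 (C=C between the carbonyl carbon and the future C10; not isolated) | [Li]OC1=C[C@H](C(C)=C)CC=C1C | intermediate
4 | (5R,6S)-2,6-dimethyl-5-(prop-1-en-2-yl)cyclohex-2-en-1-one (trans-6-methylcarvone, main epimer) | O=C1C(C)=CC[C@@H](C(C)=C)[C@@H]1C | intermediate
5 | formaldehyde (monomer from paraformaldehyde) | C=O | starting material
6 | lithium α′-dienolate of 4 (not isolated) | [Li]OC1=C(C)[C@H](C(C)=C)CC=C1C | intermediate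
7 | (5S,6R)-6-(hydroxymethyl)-2,6-dimethyl-5-(prop-1-en-2-yl)cyclohex-2-en-1-one (CH2OH trans to isopropenyl) | O=C1C(C)=CC[C@@H](C(C)=C)[C@]1(C)CO | intermediate
8 | (1R,6S)-1,3-dimethyl-2-oxo-6-(prop-1-en-2-yl)cyclohex-3-ene-1-carbaldehyde | O=C1C(C)=CC[C@@H](C(C)=C)[C@]1(C)C=O | intermediate
9 | acrolein (prop-2-enal) | C=CC=O | starting material
10 | open-chain aldehyde enolate from addition of the C4 radical to acrolein (iron-bound; drawn as the free Z enolate anion, geometry not controlled; not isolated) | O=C1C(C)=CC[C@@H](C(C)(C)C/C=C\[O-])[C@]1(C)C=O | intermediate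
11 | 2α-formyl-1β-hydroxy-11-nordrim-7-en-9-one (trans-fused, 5α-H, 10β-CH3; expected main diastereomer, C1/C2 epimers converge in step 5) | O=C1C(C)=CC[C@H]2C(C)(C)C[C@H](C=O)[C@@H](O)[C@]12C | intermediate
12 | 9-oxo-11-nordrima-1,7-diene-2-carbaldehyde | O=C1C(C)=CC[C@H]2C(C)(C)CC(C=O)=C[C@]12C | intermediate
13 | 11-nordrima-1,7-dien-9-one, (4aS,8aS)-2,5,5,8a-tetramethyl-4a,5,6,8a-tetrahydronaphthalen-1(4H)-one | O=C1C(C)=CC[C@H]2C(C)(C)CC=C[C@]12C | intermediate
14 | 11-nordrim-7-en-9-one, (4aS,8aS)-2,5,5,8a-tetramethyl-4a,5,6,7,8,8a-hexahydronaphthalen-1(4H)-one | O=C1C(C)=CC[C@H]2C(C)(C)CCC[C@]12C | intermediate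
15 | N-phenylbis(trifluoromethanesulfonimide) | O=S(=O)(N(c1ccccc1)S(=O)(=O)C(F)(F)F)C(F)(F)F | starting material
16 | lithium 11-nordrim-8-en-9-olate (C8=C9 enolate; not isolated) | [Li]OC1=C(C)CC[C@H]2C(C)(C)CCC[C@]12C | intermediate
17 | (4aS,8aS)-2,5,5,8a-tetramethyl-3,4,4a,5,6,7,8,8a-octahydronaphthalen-1-yl trifluoromethanesulfonate | O=S(=O)(OC1=C(C)CC[C@H]2C(C)(C)CCC[C@]12C)C(F)(F)F | intermediate
18 | (4-bromobut-1-yn-1-yl)trimethylsilane | C[Si](C)(C)C#CCCBr | starting material
19 | [4-(trimethylsilyl)but-3-yn-1-yl]zinc bromide (not isolated) | C[Si](C)(C)C#CCC[Zn]Br | intermediate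
20 | trimethyl{4-[(4aS,8aS)-2,5,5,8a-tetramethyl-3,4,4a,5,6,7,8,8a-octahydronaphthalen-1-yl]but-1-yn-1-yl}silane | C[Si](C)(C)C#CCCC1=C(C)CC[C@H]2C(C)(C)CCC[C@]12C | intermediate
21 | (4aS,8aS)-5-(but-3-yn-1-yl)-1,1,4a,6-tetramethyl-1,2,3,4,4a,7,8,8a-octahydronaphthalene | C#CCCC1=C(C)CC[C@H]2C(C)(C)CCC[C@]12C | intermediate
22 | methyl (S)-3-hydroxy-2-methylpropanoate | COC(=O)[C@@H](C)CO | starting material
23 | tert-butylchlorodimethylsilane | CC(C)(C)[Si](C)(C)Cl | starting material
24 | methyl (S)-3-[(tert-butyldimethylsilyl)oxy]-2-methylpropanoate | COC(=O)[C@@H](C)CO[Si](C)(C)C(C)(C)C | intermediate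
25 | (S)-3-[(tert-butyldimethylsilyl)oxy]-2-methylpropanal | O=C[C@@H](C)CO[Si](C)(C)C(C)(C)C | intermediate
26 | iodoform | IC(I)I | starting material
27 | (R,E)-tert-butyl[(4-iodo-2-methylbut-3-en-1-yl)oxy]dimethylsilane | I/C=C/[C@@H](C)CO[Si](C)(C)C(C)(C)C | intermediate
28 | (R,E)-4-iodo-2-methylbut-3-en-1-ol | I/C=C/[C@@H](C)CO | intermediate
29 | water | O | starting material
30 | (R,E)-4-iodo-2-methylbut-3-enoic acid | I/C=C/[C@@H](C)C(=O)O | intermediate
31 | (trimethylsilyl)diazomethane | C[Si](C)(C)C=[N+]=[N-] | starting material
32 | methyl (R,E)-4-iodo-2-methylbut-3-enoate | COC(=O)[C@H](C)/C=C/I | intermediate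
33 | trimethylaluminium | C[Al](C)C | starting material
34 | (E)-alkenyldimethylalane from 21 (Al on C14, CH3 on C13; not isolated) | C[Al](C)/C=C(\C)CCC1=C(C)CC[C@H]2C(C)(C)CCC[C@]12C | intermediate
35 | (E)-alkenylzinc chloride from 34 (not isolated) | Cl[Zn]/C=C(\C)CCC1=C(C)CC[C@H]2C(C)(C)CCC[C@]12C | intermediate
36 | methyl (2R,3E,5E)-2,6-dimethyl-8-[(4aS,8aS)-2,5,5,8a-tetramethyl-3,4,4a,5,6,7,8,8a-octahydronaphthalen-1-yl]octa-3,5-dienoate | COC(=O)[C@H](C)/C=C/C=C(\C)CCC1=C(C)CC[C@H]2C(C)(C)CCC[C@]12C | target

**Count and risks**

Total step count: 17. Longest linear sequence: 11 steps (steps 1–10 and 17); steps 11–16 make the iodoalkene ester in parallel.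

Steps most likely to fail:

1. Step 4. The cascade may be intercepted between its two bond-forming events: the tertiary radical may be reduced by a second hydrogen-atom transfer, or the enolate may be protonated or silylated before it reaches the C1 aldehyde. Hydride transfer to the ring-B enone would add to the loss. Fallback: the two bonds are made in separate operations. From 8, the iron-hydride reductive olefin coupling with acrolein is run in its ordinary intermolecular form (Fe(acac)3, PhSiH3, EtOH, no glycol) and stopped at the open-chain keto dialdehyde F1. F1 is then closed by an amine-catalysed intramolecular aldol condensation (pyrrolidine, AcOH, PhMe, 60 °C). Only the chain aldehyde can enolise and only the C1 aldehyde is a non-enolisable acceptor, so the closure should lead directly to enal 12, where the route is rejoined.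

2. Step 6. Oxidative addition and CO extrusion may be slow at the hindered, conjugated formyl group, so that thermal or metal-mediated decomposition of the dienone competes above 100 °C. Fallback: the formyl carbon is removed as CO2 instead of CO. From 11, Pinnick oxidation (NaClO2, NaH2PO4, 2-methylbut-2-ene) should give the β-hydroxy acid F2. Radical hydrodecarboxylation (acridinium photocatalyst with PhSSPh under blue light, or Barton decarboxylation) should give the C1 alcohol F3. Syn dehydration with the Burgess reagent (PhH, 50 °C) can only eliminate toward C2 and should return alkene 13.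

3. Step 9. Oxidative addition and transmetalation at the tetrasubstituted C9 triflate, flanked by the quaternary C10, may be slow, so that β-hydride elimination or protonation of the alkylzinc and hydrolysis of the triflate take over. Fallback: the C9–C11 bond is made by carbonyl addition instead of cross-coupling. From 14, the organocerium reagent prepared from 18 (Mg, then CeCl3, THF, −78 °C) should add 1,2 to the C9 ketone from the face opposite the angular methyl to give the tertiary allylic alcohol F4. Ionic deoxygenation (Et3SiH, BF3·OEt2, CH2Cl2, −78 °C) passes through the C7–C8–C9 allyl cation, which should take hydride at the less hindered C7 and so give the tetrasubstituted C8=C9 alkene 20.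

**Further compounds**

F1 | step 4 | (1R,6S)-1,3-dimethyl-6-(2-methyl-5-oxopentan-2-yl)-2-oxocyclohex-3-ene-1-carbaldehyde | O=C1C(C)=CC[C@@H](C(C)(C)CCC=O)[C@]1(C)C=O
F2 | step 6 | 1β-hydroxy-9-oxo-11-nordrim-7-ene-2α-carboxylic acid | O=C1C(C)=CC[C@H]2C(C)(C)C[C@H](C(=O)O)[C@@H](O)[C@]12C
F3 | step 6 | 1β-hydroxy-11-nordrim-7-en-9-one | O=C1C(C)=CC[C@H]2C(C)(C)CC[C@@H](O)[C@]12C
F4 | step 9 | 9α-[4-(trimethylsilyl)but-3-yn-1-yl]-11-nordrim-7-en-9β-ol | C[Si](C)(C)C#CCC[C@]1(O)C(C)=CC[C@H]2C(C)(C)CCC[C@]12C
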